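**Retrosynthetic overview**
- The target is unmasked in one reductive operation from its 5,7-di-O-benzyl ether, in which the sulfate is carried as a 2,2,2-trichloroethyl diester.
- Key disconnection C2–C1': an aerobic Pd(II) oxidative boron-Heck reaction joins the C2–H of 5,7-bis(benzyloxy)-6-methoxychromone to a 4-borylphenyl trichloroethyl sulfate, so the aryl ring arrives with its sulfate in place and the flavone oxidation level is restored in the same step.
- Enabling feature: ring C is a γ-pyrone whose O1–C2(H)=C3–C4=O vinylogous ester makes C2 the β-carbon that takes the aryl group while C3 holds Pd as the α-keto enolate; the C2–H is then lost by β-hydride elimination.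
- The chromone comes from a 2-hydroxyacetophenone plus one carbon; the acetophenone comes from commercial 4,6-di-O-benzyl phloroacetophenone by para-hydroxylation and selective O-methylation.
- Ring order: ring A is bought, ring C is closed by O1–C2 bond formation, ring B is attached intact in the key step.

Key step: step 5

Remark: the target has no stereocentre and no stereogenic double bond, so no stereocontrol is needed; it is drawn as the free hydrogen sulfate, so the ammonium salt formed on deprotection is converted into the acid by cation exchange.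

**Step 1**
Reactants: 1 1-[2,4-bis(benzyloxy)-6-hydroxyphenyl]ethan-1-one (commercial)
Product: 3 1-[2,4-bis(benzyloxy)-3,6-dihydroxyphenyl]ethan-1-one, via potassium aryl sulfate 2 (not isolated)
Conditions: K2S2O8, aq KOH, pyridine, 0 °C to rt; then HCl, Na2SO3, H2O/toluene, 80 °C
Reagents that add atoms: potassium peroxodisulfate, [K+].[K+].[O-]S(=O)(=O)OOS(=O)(=O)[O-]
Why: Elbs persulfate oxidation: the phenolate of 1 should attack the peroxide oxygen through its only free para carbon (C3, between the two benzyloxy groups) to give aryl sulfate 2, whose acid hydrolysis by S–O cleavage should leave the new hydroxyl group, as is classical for 2-hydroxy-4,6-dialkoxyacetophenones.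

**Step 2**
Reactants: 3 1-[2,4-bis(benzyloxy)-3,6-dihydroxyphenyl]ethan-1-one
Product: 4 1-[2,4-bis(benzyloxy)-6-hydroxy-3-methoxyphenyl]ethan-1-one
Conditions: MeI (1.05 equiv), K2CO3, acetone, 40 °C
Reagents that add atoms: iodomethane, CI
Why: Chemoselective Williamson O-methylation: the 6-OH is held in a strong hydrogen bond to the acetyl carbonyl and is far less nucleophilic, so one equivalent of iodomethane should alkylate only the 3-OH.

**Step 3**
Reactants: 4 1-[2,4-bis(benzyloxy)-6-hydroxy-3-methoxyphenyl]ethan-1-one
Product: 6 5,7-bis(benzyloxy)-6-methoxy-4H-chromen-4-one, via enaminone 5 (not isolated)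
Conditions: DMF-DMA, toluene, 100 °C; evaporate; then conc. HCl, CH2Cl2, rt
Reagents that add atoms: N,N-dimethylformamide dimethyl acetal, COC(OC)N(C)C
Why: Enaminone chromone synthesis: condensation of the methyl ketone with the formamide acetal should give enaminone 5, and acid should trigger attack of the phenolic oxygen on the β-carbon with loss of dimethylamine (6-endo-trig addition–elimination), closing ring C with C2 and C3 unsubstituted.

**Step 4**
Reactants: 7 4-(4,4,5,5-tetramethyl-1,3,2-dioxaborolan-2-yl)phenol (commercial)
Product: 8 2,2,2-trichloroethyl 4-(4,4,5,5-tetramethyl-1,3,2-dioxaborolan-2-yl)phenyl sulfate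
Conditions: Cl3CCH2OSO2Cl, Et3N, DMAP (cat.), THF, 0 °C to rt
Reagents that add atoms: 2,2,2-trichloroethyl chlorosulfate, ClS(=O)(=O)OCC(Cl)(Cl)Cl
Why: O-sulfonylation of the phenol with a chlorosulfate ester, the known entry to trichloroethyl-protected aryl sulfates, should give the neutral sulfate diester, and the pinacol boronate should tolerate it.

**Step 5**
Reactants: 6 5,7-bis(benzyloxy)-6-methoxy-4H-chromen-4-one; 8 2,2,2-trichloroethyl 4-(4,4,5,5-tetramethyl-1,3,2-dioxaborolan-2-yl)phenyl sulfate
Product: 9 4-[5,7-bis(benzyloxy)-6-methoxy-4-oxo-4H-chromen-2-yl]phenyl 2,2,2-trichloroethyl sulfate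
Conditions: Pd(TFA)2 (10 mol %), 5-nitro-1,10-phenanthroline (20 mol %), 8 (1.5 equiv), O2 (1 atm), DMSO, 80–100 °C
Reagents that add atoms: none
Why: Oxidative boron-Heck C–H arylation: transmetalation of 8 to Pd(II) should give an aryl–Pd species that inserts the C2=C3 bond of 6 with aryl to C2 and Pd to C3, the regiochemistry being set by the O1–C2=C3–C4=O vinylogous ester, which places Pd on the α-keto carbon as an enolate. This Pd enolate can change face through its O-bound form, so syn β-hydride elimination of the C2–H should regenerate the γ-pyrone and deliver the flavone directly, with Pd–H reoxidised by O2. The closest known reaction type is the Pd(II)/O2 conjugate addition–β-hydride elimination of arylboronic acids and their pinacol esters to chromones, which gives flavones. No ring is closed and no stereocentre remains, because the transient C2 and C3 centres are erased by the elimination. The step needs C2 over C3 arylation, which the polarisation of the pyrone enone secures, and flavone over flavanone, which is secured because any flavanone formed by protonolysis should be dehydrogenated by the same Pd(II)/DMSO/O2 system. The medium is phosphine-free, base-free and non-reductive, so the O-benzyl ethers and the trichloroethyl sulfate diester should pass through unchanged.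

**Step 6**
Reactants: 9 4-[5,7-bis(benzyloxy)-6-methoxy-4-oxo-4H-chromen-2-yl]phenyl 2,2,2-trichloroethyl sulfate
Product: 11 hispidulin 4'-sulfate [4-(5,7-dihydroxy-6-methoxy-4-oxo-4H-chromen-2-yl)phenyl hydrogen sulfate], via ammonium salt 10 (not isolated)
Conditions: 10% Pd/C, HCO2NH4, MeOH/THF, rt; filter; then Dowex 50W-X8 (H+ form), H2O/MeOH, 0 °C; lyophilise
Reagents that add atoms: none
Why: Catalytic transfer hydrogenolysis should cleave both O-benzyl ethers, and the same Pd/formate system should remove the trichloroethyl group by reductive β-elimination to the aryl sulfate monoester anion (the known deprotection of trichloroethyl aryl sulfates), after which cold cation exchange should give the free hydrogen sulfate.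

**Compound list**
1 | 1-[2,4-bis(benzyloxy)-6-hydroxyphenyl]ethan-1-one | CC(=O)c1c(O)cc(OCc2ccccc2)cc1OCc1ccccc1 | starting material
2 | potassium 3-acetyl-2,6-bis(benzyloxy)-4-hydroxyphenyl sulfate | CC(=O)c1c(O)cc(OCc2ccccc2)c(OS(=O)(=O)[O-])c1OCc1ccccc1.[K+] | intermediate
3 | 1-[2,4-bis(benzyloxy)-3,6-dihydroxyphenyl]ethan-1-one | CC(=O)c1c(O)cc(OCc2ccccc2)c(O)c1OCc1ccccc1 | intermediate
4 | 1-[2,4-bis(benzyloxy)-6-hydroxy-3-methoxyphenyl]ethan-1-one | CC(=O)c1c(O)cc(OCc2ccccc2)c(OC)c1OCc1ccccc1 | intermediate
5 | (E)-1-[2,4-bis(benzyloxy)-6-hydroxy-3-methoxyphenyl]-3-(dimethylamino)prop-2-en-1-one | CN(C)/C=C/C(=O)c1c(O)cc(OCc2ccccc2)c(OC)c1OCc1ccccc1 | intermediate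
6 | 5,7-bis(benzyloxy)-6-methoxy-4H-chromen-4-one | COc1c(OCc2ccccc2)cc2occc(=O)c2c1OCc1ccccc1 | intermediate
7 | 4-(4,4,5,5-tetramethyl-1,3,2-dioxaborolan-2-yl)phenol | CC1(C)OB(OC1(C)C)c1ccc(O)cc1 | starting material
8 | 2,2,2-trichloroethyl 4-(4,4,5,5-tetramethyl-1,3,2-dioxaborolan-2-yl)phenyl sulfate | CC1(C)OB(OC1(C)C)c1ccc(OS(=O)(=O)OCC(Cl)(Cl)Cl)cc1 | intermediate
9 | 4-[5,7-bis(benzyloxy)-6-methoxy-4-oxo-4H-chromen-2-yl]phenyl 2,2,2-trichloroethyl sulfate | COc1c(OCc2ccccc2)cc2oc(-c3ccc(OS(=O)(=O)OCC(Cl)(Cl)Cl)cc3)cc(=O)c2c1OCc1ccccc1 | intermediate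
10 | ammonium 4-(5,7-dihydroxy-6-methoxy-4-oxo-4H-chromen-2-yl)phenyl sulfate | [NH4+].COc1c(O)cc2oc(-c3ccc(OS(=O)(=O)[O-])cc3)cc(=O)c2c1O | intermediate
11 | hispidulin 4'-sulfate | COc1c(O)cc2oc(-c3ccc(OS(=O)(=O)O)cc3)cc(=O)c2c1O | target

**Step count**
Total steps: 6. Longest linear sequence: 5 (steps 1, 2, 3, 5, 6); step 4 is a one-step side branch.

**Steps most likely to fail**

Step 5. Carbopalladation of the electron-rich 5,7-dialkoxy pyrone may be slow, so oxidative homocoupling or protodeboronation of the boronate could win, and the trichloroethyl sulfate may erode at the temperature needed. The fallback reverses the polarity of the union. Setting out from 6, C2-selective deprotonative zincation with TMPZnCl·LiCl (THF, 0 °C to rt) should give [5,7-bis(benzyloxy)-6-methoxy-4-oxo-4H-chromen-2-yl]zinc chloride F1. Negishi coupling (Pd(dba)2, tri(2-furyl)phosphine, THF, 50 °C) with 4-iodophenyl 2,2,2-trichloroethyl sulfate F2 then forms the same bond; F2 is made from commercial 4-iodophenol and 2,2,2-trichloroethyl chlorosulfate (Et3N, DMAP, THF). The fallback comes back to the route at 9.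

Step 1. The persulfate oxidation may stall at low conversion, over-oxidise the product, or suffer from poor solubility of the dibenzyl phenolate in aqueous alkali, and some benzyl ether may be lost during the acidic sulfate hydrolysis. The fallback replaces the direct hydroxylation by oxidation to a quinone and reduction. Setting out from 1, Teuber oxidation with Fremy's salt (KH2PO4 buffer, acetone/H2O, rt) should give 2-acetyl-3,5-bis(benzyloxy)cyclohexa-2,5-diene-1,4-dione F3. Reduction with Na2S2O4 (EtOAc/H2O, rt) comes back to the route at 3.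

Step 6. Over-reduction of the C2=C3 bond of the pyrone, or hydrodechlorination of the trichloroethyl group without fragmentation, may compete with the intended cleavages, and the free hydrogen sulfate may hydrolyse during acid exchange. The fallback avoids hydrogen on palladium. Setting out from 9, acidolytic debenzylation with TFA and pentamethylbenzene (rt), which the acid-stable sulfate diester should survive, gives 4-(5,7-dihydroxy-6-methoxy-4-oxo-4H-chromen-2-yl)phenyl 2,2,2-trichloroethyl sulfate F4. Zinc dust and HCO2NH4 (MeOH, rt) then cleave the trichloroethyl group by reductive β-elimination, and the fallback comes back to the route at 10.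

**Further compounds**
F1 | step 5 | [5,7-bis(benzyloxy)-6-methoxy-4-oxo-4H-chromen-2-yl]zinc chloride | COc1c(OCc2ccccc2)cc2oc([Zn]Cl)cc(=O)c2c1OCc1ccccc1
F2 | step 5 | 4-iodophenyl 2,2,2-trichloroethyl sulfate | O=S(=O)(Oc1ccc(I)cc1)OCC(Cl)(Cl)Cl
F3 | step 1 | 2-acetyl-3,5-bis(benzyloxy)cyclohexa-2,5-diene-1,4-dione | CC(=O)C1=C(OCc2ccccc2)C(=O)C(OCc2ccccc2)=CC1=O
F4 | step 6 | 4-(5,7-dihydroxy-6-methoxy-4-oxo-4H-chromen-2-yl)phenyl 2,2,2-trichloroethyl sulfate | COc1c(O)cc2oc(-c3ccc(OS(=O)(=O)OCC(Cl)(Cl)Cl)cc3)cc(=O)c2c1O
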